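**Retrosynthetic overview**

1. Locants follow prostanoid numbering (C1 ester carbon, ring C8–C12). The plan rests on the β-acetoxy ketone C9(=O)–C8(H)–C7(OAc) attached to the five-membered ring C8–C12, read as a 2-isoxazoline C9=N–O–C7 fused to that ring at C8–C9.
2. Late disconnections: C12–OH from its triethylsilyl ether; C10–Cl and C10=C11 from the saturated C9 ketone (α-chlorination, α-selenenylation, selenoxide elimination); C7–OAc and C9=O from the isoxazoline by N–O cleavage.
3. Key disconnection: C8–C9 and O–C7, formed together by intramolecular nitrile oxide cycloaddition of an acyclic C9 aldoxime onto the (E)-C7=C8 alkene. The carbocycle C8–C12 and the isoxazoline close in this single step; the isoxazoline is opened again one step later.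
4. Acyclic precursor: C5=C6 (Z) and C7=C8 (E) by two Wittig olefinations from a C8 aldehyde; C13–C14 by alkynylation of a 2,2-disubstituted epoxide, then Lindlar reduction (14Z).
5. C12 is set by Sharpless epoxidation of a 2-substituted allylic alcohol whose carbons C8 to C12 come from cyclopentene (ozonolysis, α-methylenation, reduction).

Key step: step 14

Remark: oxime 24 and the C10 centres of 32, 34 and 35 arise as isomer mixtures that converge in the following step, so 24 is drawn as the E oxime and C10 is left open in the SMILES.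

**Route**

Step 1
Reactants: 1 cyclopentene
Product: 4 5,5-dimethoxypentanal, via hydroperoxy aldehyde 2 (not isolated), via hydroperoxy acetal 3 (not isolated)
Conditions: O3, CH2Cl2–MeOH, −78 °C; TsOH·H2O (cat.), rt; NaHCO3; Me2S, rt
Reagents that add atoms: ozone [O-][O+]=O; methanol CO
Why: Ozonolysis in methanol leaves an aldehyde at one terminus and a methoxy hydroperoxide at the other, so acid-catalysed acetalisation of the free aldehyde followed by sulfide reduction of the hydroperoxide differentiates the two ends (unsymmetrical ozonolytic cleavage of a cycloalkene).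

Step 2
Reactants: 4 5,5-dimethoxypentanal
Product: 5 5,5-dimethoxy-2-methylidenepentanal
Conditions: aq. HCHO, pyrrolidine (cat.), EtCO2H (cat.), i-PrOH, 45 °C
Reagents that add atoms: formaldehyde C=O
Why: Amine/acid-catalysed Mannich condensation with formaldehyde and loss of the amine (aldehyde α-methylenation) installs the C13 methylene next to the C8 aldehyde under nearly neutral conditions that leave the acetal intact.

Step 3
Reactants: 5 5,5-dimethoxy-2-methylidenepentanal
Product: 6 5,5-dimethoxy-2-methylidenepentan-1-ol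
Conditions: NaBH4, CeCl3·7H2O, MeOH, −20 °C
Reagents that add atoms: none
Why: Luche reduction delivers hydride in the 1,2 sense to the enal and gives the 2-substituted allylic alcohol without conjugate reduction.

Step 4
Reactants: 6 5,5-dimethoxy-2-methylidenepentan-1-ol
Product: 7 [(2R)-2-(3,3-dimethoxypropyl)oxiran-2-yl]methanol
Conditions: Ti(OiPr)4 (cat.), D-(−)-diethyl tartrate (cat.), t-BuOOH, 4 Å MS, CH2Cl2, −25 °C
Reagents that add atoms: tert-butyl hydroperoxide CC(C)(C)OO
Why: Sharpless asymmetric epoxidation of the 2-substituted allylic alcohol; with D-(−)-tartrate the titanium-bound peroxide delivers oxygen to the alkene face that gives the (R)-epoxide, which fixes the C12 carbinol configuration of the target.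

Step 5
Reactants: 7 [(2R)-2-(3,3-dimethoxypropyl)oxiran-2-yl]methanol
Product: 8 {[(2S)-2-(3,3-dimethoxypropyl)oxiran-2-yl]methoxy}triethylsilane
Conditions: Et3SiCl, imidazole, CH2Cl2, 0 °C
Reagents that add atoms: chlorotriethylsilane CC[Si](Cl)(CC)CC
Why: Silylation of the primary alcohol blocks Payne rearrangement in the next step and installs the ether that is later oxidised directly to the C8 aldehyde.

Step 6
Reactants: 8 {[(2S)-2-(3,3-dimethoxypropyl)oxiran-2-yl]methoxy}triethylsilane; 9 hept-1-yne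
Product: 11 (2S)-2-(3,3-dimethoxypropyl)-1-[(triethylsilyl)oxy]dec-4-yn-2-ol, via heptynyllithium 10 (not isolated)
Conditions: 9, n-BuLi, THF, −78 °C; BF3·OEt2; then 8, −78 °C
Reagents that add atoms: none
Why: BF3-promoted alkynylation of the epoxide: the lithium acetylide–BF3 reagent attacks the unsubstituted CH2 terminus (C13) by SN2, so the quaternary C12–O bond and its configuration are untouched, and aldehyde-derived dimethyl acetals tolerate these conditions at −78 °C.

Step 7
Reactants: 11 (2S)-2-(3,3-dimethoxypropyl)-1-[(triethylsilyl)oxy]dec-4-yn-2-ol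
Product: 12 (2S,4Z)-2-(3,3-dimethoxypropyl)-1-[(triethylsilyl)oxy]dec-4-en-2-ol
Conditions: H2 (1 atm), Pd/CaCO3 poisoned with Pb(OAc)2 (Lindlar catalyst), quinoline, EtOAc, rt
Reagents that add atoms: none
Why: Lindlar semi-hydrogenation adds hydrogen syn to the only alkyne present and gives the 14Z alkene.

Step 8
Reactants: 12 (2S,4Z)-2-(3,3-dimethoxypropyl)-1-[(triethylsilyl)oxy]dec-4-en-2-ol
Product: 13 (2S,4Z)-2-(3,3-dimethoxypropyl)-1,2-bis[(triethylsilyl)oxy]dec-4-ene
Conditions: Et3SiCl, imidazole, DMAP (cat.), DMF, 50 °C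
Reagents that add atoms: chlorotriethylsilane CC[Si](Cl)(CC)CC
Why: DMAP-catalysed silylation of the tertiary alcohol with the small triethylsilyl chloride; triflate-free conditions are chosen because a silyl triflate with a pyridine base would attack the dimethyl acetal.

Step 9
Reactants: 13 (2S,4Z)-2-(3,3-dimethoxypropyl)-1,2-bis[(triethylsilyl)oxy]dec-4-ene
Product: 15 (2S,4Z)-2-(3,3-dimethoxypropyl)-2-[(triethylsilyl)oxy]dec-4-enal, via alkoxysulfonium chloride 14 (not isolated)
Conditions: (COCl)2, DMSO, CH2Cl2, −78 → −40 °C; Et3N, −78 °C → rt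
Reagents that add atoms: none
Why: Under Swern conditions a primary triethylsilyl ether is cleaved and oxidised in one operation while the tertiary silyl ether and the acetal are inert, and the resulting aldehyde has no α-hydrogen and cannot epimerise.

Step 10
Reactants: 15 (2S,4Z)-2-(3,3-dimethoxypropyl)-2-[(triethylsilyl)oxy]dec-4-enal; 16 (triphenylphosphoranylidene)acetaldehyde
Product: 17 (2E,4S,6Z)-4-(3,3-dimethoxypropyl)-4-[(triethylsilyl)oxy]dodeca-2,6-dienal
Conditions: toluene, 85 °C
Reagents that add atoms: none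
Why: Wittig olefination with the stabilised formylmethylene ylide is E-selective and gives the enal with the 7E geometry required for the cycloaddition.

Step 11
Reactants: 17 (2E,4S,6Z)-4-(3,3-dimethoxypropyl)-4-[(triethylsilyl)oxy]dodeca-2,6-dienal; 18 (4-carboxybutyl)triphenylphosphonium bromide
Product: 21 methyl (5Z,7E,9S,11Z)-9-(3,3-dimethoxypropyl)-9-[(triethylsilyl)oxy]heptadeca-5,7,11-trienoate, via phosphorus ylide 19 (not isolated), via sodium carboxylate 20 (not isolated)
Conditions: 18, NaN(SiMe3)2, THF, 0 °C; 17, −78 → 0 °C; then MeI, DMF, rt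
Reagents that add atoms: iodomethane CI
Why: Wittig olefination with the non-stabilised ylide under lithium-free conditions gives the 5Z alkene, and the sodium carboxylate is alkylated in the same flask by iodomethane (SN2 esterification).

Step 12
Reactants: 21 methyl (5Z,7E,9S,11Z)-9-(3,3-dimethoxypropyl)-9-[(triethylsilyl)oxy]heptadeca-5,7,11-trienoate
Product: 23 methyl (5Z,7E,9S,11Z)-9-(3-oxopropyl)-9-[(triethylsilyl)oxy]heptadeca-5,7,11-trienoate, via collidinium salt 22 (not isolated)
Conditions: Et3SiOSO2CF3, 2,4,6-collidine, CH2Cl2, 0 °C; then H2O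
Reagents that add atoms: water O
Why: Silyl triflate/collidine acetal cleavage: the aldehyde-derived dimethyl acetal is converted into a collidinium N,O-acetal that water hydrolyses to the aldehyde under non-acidic conditions, which spares the ionisable tertiary dienylic silyl ether and the ester.

Step 13
Reactants: 23 methyl (5Z,7E,9S,11Z)-9-(3-oxopropyl)-9-[(triethylsilyl)oxy]heptadeca-5,7,11-trienoate
Product: 24 methyl (5Z,7E,9S,11Z)-9-[(3E)-3-(hydroxyimino)propyl]-9-[(triethylsilyl)oxy]heptadeca-5,7,11-trienoate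
Conditions: NH2OH·HCl, pyridine, EtOH, 0 °C → rt
Reagents that add atoms: hydroxylamine hydrochloride NO.Cl
Why: Condensation of the aldehyde with hydroxylamine (oxime formation) is fast and selective, and both oxime isomers serve in the next step.

Step 14
Reactants: 24 methyl (5Z,7E,9S,11Z)-9-[(3E)-3-(hydroxyimino)propyl]-9-[(triethylsilyl)oxy]heptadeca-5,7,11-trienoate
Product: 27 methyl (5Z)-6-[(3S,3aR,4S)-4-[(2Z)-oct-2-en-1-yl]-4-[(triethylsilyl)oxy]-3a,4,5,6-tetrahydro-3H-cyclopenta[c][1,2]oxazol-3-yl]hex-5-enoate, via hydroximoyl chloride 25 (not isolated), via nitrile oxide 26 (not isolated)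
Conditions: NCS, pyridine (cat.), CHCl3, 0 °C → rt; then Et3N (slow addition), CH2Cl2 (high dilution), rt
Reagents that add atoms: none
Why: Chlorination of the aldoxime gives the hydroximoyl chloride, from which triethylamine releases the C9 nitrile oxide; this adds in a concerted suprafacial 1,3-dipolar cycloaddition across the proximal (E)-C7=C8 alkene, forming C8–C9 and O–C7 (closest known type: intramolecular nitrile oxide–alkene cycloaddition of a hex-5-enyl nitrile oxide). The carbocycle C8–C12 closes in the 5-exo mode (C9 bonds to the near alkene carbon C8), and the isoxazoline ring (C9, N, O, C7, C8) is completed in the same event as the cycloadduct ring fused at C8–C9. C7 is set relative to C8 by the E alkene geometry, which is transcribed stereospecifically into the trans arrangement of C6 and C12 on the isoxazoline. C8 is set by the quaternary C12: in the favoured transition state the C12–O bond lies near the alkene plane (inside-alkoxy arrangement) and the larger CH2 of the octenyl chain points away from the forming C7–C8 unit, so C7 should end up cis to the silyloxy group and trans to the octenyl chain. The step needs face selectivity and site selectivity; the three-atom tether secures the site (only C7=C8 can be reached, C5=C6 would require a seven-membered ring), and geminal substitution at C12 with slow base addition at high dilution favours ring closure over furoxan formation.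

Step 15
Reactants: 27 methyl (5Z)-6-[(3S,3aR,4S)-4-[(2Z)-oct-2-en-1-yl]-4-[(triethylsilyl)oxy]-3a,4,5,6-tetrahydro-3H-cyclopenta[c][1,2]oxazol-3-yl]hex-5-enoate
Product: 29 methyl (5Z,7S)-7-hydroxy-7-[(1R,2S)-2-[(2Z)-oct-2-en-1-yl]-5-oxo-2-[(triethylsilyl)oxy]cyclopentyl]hept-5-enoate, via hydroxy imine 28 (not isolated)
Conditions: Mo(CO)6, MeCN–H2O, 80 °C
Reagents that add atoms: water O
Why: Mo(CO)6 cleaves the N–O bond reductively and the β-hydroxy imine hydrolyses in the wet medium to the β-hydroxy ketone (isoxazoline-to-aldol unmasking), without touching alkenes, ester or silyl ether and without involving the C7 and C8 centres.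

Step 16
Reactants: 29 methyl (5Z,7S)-7-hydroxy-7-[(1R,2S)-2-[(2Z)-oct-2-en-1-yl]-5-oxo-2-[(triethylsilyl)oxy]cyclopentyl]hept-5-enoate
Product: 30 methyl (5Z,7S)-7-acetoxy-7-[(1R,2S)-2-[(2Z)-oct-2-en-1-yl]-5-oxo-2-[(triethylsilyl)oxy]cyclopentyl]hept-5-enoate
Conditions: Ac2O, pyridine, DMAP (cat.), CH2Cl2, 0 °C
Reagents that add atoms: acetic anhydride CC(=O)OC(C)=O
Why: Pyridine/DMAP-mediated acetylation of the secondary C7 alcohol; the tertiary C12 oxygen is silylated and low temperature limits β-elimination of the new acetate.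

Step 17
Reactants: 30 methyl (5Z,7S)-7-acetoxy-7-[(1R,2S)-2-[(2Z)-oct-2-en-1-yl]-5-oxo-2-[(triethylsilyl)oxy]cyclopentyl]hept-5-enoate
Product: 32 10-chloro derivative of 30 (both C10 epimers), via enol silane 31 (not isolated)
Conditions: LiN(SiMe3)2, Me3SiCl, THF, −78 °C; volatiles removed; then NCS, CH2Cl2, 0 °C
Reagents that add atoms: N-chlorosuccinimide O=C1CCC(=O)N1Cl
Why: Kinetic enolisation under in situ silylation takes place at the unhindered C10 methylene and not at the C8 methine flanked by quaternary C12 or at the less acidic acetate, and the silyl enol ether is chlorinated by NCS (electrophilic α-chlorination of a silyl enol ether).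

Step 18
Reactants: 32 10-chloro derivative of 30 (both C10 epimers)
Product: 34 10-chloro-10-(phenylselanyl) derivative of 30 (both C10 epimers), via lithium enolate 33 (not isolated)
Conditions: LiN(SiMe3)2, THF, −78 °C; then PhSeCl, −78 °C
Reagents that add atoms: benzeneselenenyl chloride Cl[Se]c1ccccc1
Why: The remaining C10–H, acidified by chlorine, is removed selectively and the chloro enolate is trapped at carbon by PhSeCl (enolate selenenylation).

Step 19
Reactants: 34 10-chloro-10-(phenylselanyl) derivative of 30 (both C10 epimers)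
Product: 36 methyl (5Z,7S)-7-acetoxy-7-[(1R,2S)-4-chloro-2-[(2Z)-oct-2-en-1-yl]-5-oxo-2-[(triethylsilyl)oxy]cyclopent-3-en-1-yl]hept-5-enoate, via selenoxide 35 (not isolated)
Conditions: NaIO4, THF–H2O, 0 °C → rt
Reagents that add atoms: none
Why: Oxidation to the selenoxide and syn elimination toward C11 (the only β-hydrogens) gives the 2-chloro enone without base, and the fully substituted selenium-bearing carbon excludes a seleno-Pummerer pathway.

Step 20
Reactants: 36 methyl (5Z,7S)-7-acetoxy-7-[(1R,2S)-4-chloro-2-[(2Z)-oct-2-en-1-yl]-5-oxo-2-[(triethylsilyl)oxy]cyclopent-3-en-1-yl]hept-5-enoate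
Product: 37 punaglandin 8
Conditions: HF·pyridine, THF, 0 °C → rt
Reagents that add atoms: none
Why: HF·pyridine cleaves the tertiary triethylsilyl ether (fluoride-mediated desilylation) under mildly acidic conditions that avoid base-induced loss of the 7-acetate.

**Compound list**

1 | cyclopentene | C1=CCCC1 | starting material
2 | 5-hydroperoxy-5-methoxypentanal | O=CCCCC(OC)OO | intermediate
3 | 1-hydroperoxy-1,5,5-trimethoxypentane | COC(OO)CCCC(OC)OC | intermediate
4 | 5,5-dimethoxypentanal | O=CCCCC(OC)OC | intermediate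
5 | 5,5-dimethoxy-2-methylidenepentanal | C=C(C=O)CCC(OC)OC | intermediate
6 | 5,5-dimethoxy-2-methylidenepentan-1-ol | C=C(CO)CCC(OC)OC | intermediate
7 | [(2R)-2-(3,3-dimethoxypropyl)oxiran-2-yl]methanol | OC[C@]1(CCC(OC)OC)CO1 | intermediate
8 | {[(2S)-2-(3,3-dimethoxypropyl)oxiran-2-yl]methoxy}triethylsilane (same arrangement at C12 as 7; the descriptor changes by priority only) | CC[Si](CC)(CC)OC[C@]1(CCC(OC)OC)CO1 | intermediate
9 | hept-1-yne | CCCCCC#C | starting material
10 | hept-1-yn-1-yllithium | [Li]C#CCCCCC | intermediate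
11 | (2S)-2-(3,3-dimethoxypropyl)-1-[(triethylsilyl)oxy]dec-4-yn-2-ol | CCCCCC#CC[C@@](CO[Si](CC)(CC)CC)(O)CCC(OC)OC | intermediate
12 | (2S,4Z)-2-(3,3-dimethoxypropyl)-1-[(triethylsilyl)oxy]dec-4-en-2-ol | CCCCC/C=C\C[C@@](CO[Si](CC)(CC)CC)(O)CCC(OC)OC | intermediate
13 | (2S,4Z)-2-(3,3-dimethoxypropyl)-1,2-bis[(triethylsilyl)oxy]dec-4-ene | CCCCC/C=C\C[C@@](CO[Si](CC)(CC)CC)(O[Si](CC)(CC)CC)CCC(OC)OC | intermediate
14 | C8 alkoxydimethylsulfonium chloride derived from 13 (primary silyl group replaced by SMe2+) | CCCCC/C=C\C[C@@](CO[S+](C)C)(O[Si](CC)(CC)CC)CCC(OC)OC.[Cl-] | intermediate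
15 | (2S,4Z)-2-(3,3-dimethoxypropyl)-2-[(triethylsilyl)oxy]dec-4-enal | CCCCC/C=C\C[C@@](C=O)(O[Si](CC)(CC)CC)CCC(OC)OC | intermediate
16 | (triphenylphosphoranylidene)acetaldehyde | O=CC=P(c1ccccc1)(c1ccccc1)c1ccccc1 | starting material
17 | (2E,4S,6Z)-4-(3,3-dimethoxypropyl)-4-[(triethylsilyl)oxy]dodeca-2,6-dienal | CCCCC/C=C\C[C@@](/C=C/C=O)(O[Si](CC)(CC)CC)CCC(OC)OC | intermediate
18 | (4-carboxybutyl)triphenylphosphonium bromide | OC(=O)CCCC[P+](c1ccccc1)(c1ccccc1)c1ccccc1.[Br-] | starting material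
19 | sodium 5-(triphenylphosphoranylidene)pentanoate | [Na+].[O-]C(=O)CCCC=P(c1ccccc1)(c1ccccc1)c1ccccc1 | intermediate
20 | sodium (5Z,7E,9S,11Z)-9-(3,3-dimethoxypropyl)-9-[(triethylsilyl)oxy]heptadeca-5,7,11-trienoate | CCCCC/C=C\C[C@@](/C=C/C=C\CCCC(=O)[O-])(O[Si](CC)(CC)CC)CCC(OC)OC.[Na+] | intermediate
21 | methyl (5Z,7E,9S,11Z)-9-(3,3-dimethoxypropyl)-9-[(triethylsilyl)oxy]heptadeca-5,7,11-trienoate | CCCCC/C=C\C[C@@](/C=C/C=C\CCCC(=O)OC)(O[Si](CC)(CC)CC)CCC(OC)OC | intermediate
22 | C9 N,O-acetal of 21 in which one methoxy group is replaced by 2,4,6-trimethylpyridinium-1-yl (triflate salt) | CCCCC/C=C\C[C@@](/C=C/C=C\CCCC(=O)OC)(O[Si](CC)(CC)CC)CCC(OC)[n+]1c(C)cc(C)cc1C.[O-]S(=O)(=O)C(F)(F)F | intermediate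
23 | methyl (5Z,7E,9S,11Z)-9-(3-oxopropyl)-9-[(triethylsilyl)oxy]heptadeca-5,7,11-trienoate | CCCCC/C=C\C[C@@](/C=C/C=C\CCCC(=O)OC)(O[Si](CC)(CC)CC)CCC=O | intermediate
24 | methyl (5Z,7E,9S,11Z)-9-[(3E)-3-(hydroxyimino)propyl]-9-[(triethylsilyl)oxy]heptadeca-5,7,11-trienoate (C9 aldoxime, prostanoid numbering) | CCCCC/C=C\C[C@@](/C=C/C=C\CCCC(=O)OC)(O[Si](CC)(CC)CC)CC/C=N/O | intermediate
25 | C9 hydroximoyl chloride of 24 | CCCCC/C=C\C[C@@](/C=C/C=C\CCCC(=O)OC)(O[Si](CC)(CC)CC)CCC(Cl)=NO | intermediate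
26 | C9 nitrile oxide of 24 | CCCCC/C=C\C[C@@](/C=C/C=C\CCCC(=O)OC)(O[Si](CC)(CC)CC)CCC#[N+][O-] | intermediate
27 | methyl (5Z)-6-[(3S,3aR,4S)-4-[(2Z)-oct-2-en-1-yl]-4-[(triethylsilyl)oxy]-3a,4,5,6-tetrahydro-3H-cyclopenta[c][1,2]oxazol-3-yl]hex-5-enoate (C7 cis to the C12 silyloxy group) | CCCCC/C=C\C[C@@]1(O[Si](CC)(CC)CC)CCC2=NO[C@@H](/C=C\CCCC(=O)OC)[C@H]12 | intermediate
28 | 9-imino-7-hydroxy compound from N–O cleavage of 27 (C7, C8, C12 as in 27) | CCCCC/C=C\C[C@@]1(O[Si](CC)(CC)CC)CCC(=N)[C@@H]1[C@H](/C=C\CCCC(=O)OC)O | intermediate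
29 | methyl (5Z,7S)-7-hydroxy-7-[(1R,2S)-2-[(2Z)-oct-2-en-1-yl]-5-oxo-2-[(triethylsilyl)oxy]cyclopentyl]hept-5-enoate | CCCCC/C=C\C[C@@]1(O[Si](CC)(CC)CC)CCC(=O)[C@@H]1[C@H](/C=C\CCCC(=O)OC)O | intermediate
30 | methyl (5Z,7S)-7-acetoxy-7-[(1R,2S)-2-[(2Z)-oct-2-en-1-yl]-5-oxo-2-[(triethylsilyl)oxy]cyclopentyl]hept-5-enoate | CCCCC/C=C\C[C@@]1(O[Si](CC)(CC)CC)CCC(=O)[C@@H]1[C@H](/C=C\CCCC(=O)OC)OC(C)=O | intermediate
31 | C9 trimethylsilyl enol ether (C9=C10) of 30 | CCCCC/C=C\C[C@@]1(O[Si](CC)(CC)CC)CC=C(O[Si](C)(C)C)[C@@H]1[C@H](/C=C\CCCC(=O)OC)OC(C)=O | intermediate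
32 | 10-chloro derivative of 30 (both C10 epimers; C7, C8, C12 as in 30) | CCCCC/C=C\C[C@@]1(O[Si](CC)(CC)CC)CC(Cl)C(=O)[C@@H]1[C@H](/C=C\CCCC(=O)OC)OC(C)=O | intermediate
33 | lithium C9–C10 enolate of 32 | CCCCC/C=C\C[C@@]1(O[Si](CC)(CC)CC)CC(Cl)=C([O-])[C@@H]1[C@H](/C=C\CCCC(=O)OC)OC(C)=O.[Li+] | intermediate
34 | 10-chloro-10-(phenylselanyl) derivative of 30 (both C10 epimers) | CCCCC/C=C\C[C@@]1(O[Si](CC)(CC)CC)CC(Cl)([Se]c2ccccc2)C(=O)[C@@H]1[C@H](/C=C\CCCC(=O)OC)OC(C)=O | intermediate
35 | Se-oxide of 34 | CCCCC/C=C\C[C@@]1(O[Si](CC)(CC)CC)CC(Cl)([Se](=O)c2ccccc2)C(=O)[C@@H]1[C@H](/C=C\CCCC(=O)OC)OC(C)=O | intermediate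
36 | methyl (5Z,7S)-7-acetoxy-7-[(1R,2S)-4-chloro-2-[(2Z)-oct-2-en-1-yl]-5-oxo-2-[(triethylsilyl)oxy]cyclopent-3-en-1-yl]hept-5-enoate | CCCCC/C=C\C[C@@]1(O[Si](CC)(CC)CC)C=C(Cl)C(=O)[C@@H]1[C@H](/C=C\CCCC(=O)OC)OC(C)=O | intermediate
37 | punaglandin 8, methyl (5Z,7S)-7-acetoxy-7-[(1R,2S)-4-chloro-2-hydroxy-2-[(2Z)-oct-2-en-1-yl]-5-oxocyclopent-3-en-1-yl]hept-5-enoate | CCCCC/C=C\C[C@@]1(O)C=C(Cl)C(=O)[C@@H]1[C@H](/C=C\CCCC(=O)OC)OC(C)=O | target

**Step count and risks**

Total: 20 steps. Longest linear sequence: 20 steps, from cyclopentene 1 to 37.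

Steps most likely to fail:

Step 14. The nitrile oxide may discriminate poorly between the two faces of the C7=C8 alkene, giving the 7,8-diepi cycloadduct beside 27, or it may dimerise before it cyclises. The fallback is an intramolecular silyl nitronate cycloaddition, a bulkier dipole with a later transition state. It sets out from aldehyde 23. NaBH4 in MeOH should give the primary alcohol F1. I2, PPh3 and imidazole (dark, 0 °C) should convert it into the iodide F2, and NaNO2 with phloroglucinol in DMSO into the nitroalkane F3. Me3SiCl and Et3N in benzene should give the silyl nitronate F4, which cyclises onto C7=C8 to the N-silyloxy isoxazolidine F5. Catalytic TsOH in Et2O should then expel trimethylsilanol, and the route is rejoined at isoxazoline 27.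

Step 17. Competing enolisation toward C8 would expel the 7-acetate by β-elimination, and the acetate itself may be enolised. The fallback postpones the acetate until after chlorination and sets out from ketol 29. LiN(SiMe3)2 (2 equiv) with Me3SiCl at −78 °C should give the bis-silylated enol ether F6, and NCS the 7-silyloxy chloro ketone F7. AcOH–THF–H2O should remove the secondary trimethylsilyl ether to give the hydroxy chloro ketone F8. Ac2O/pyridine at 0 °C then returns to the route at 32.

Step 18. Selenenylation of the congested chloro enolate may be slow or unselective, with Favorskii-type or elimination pathways competing. The fallback is a second chlorination followed by dehydrochlorination and sets out from 32. LiN(SiMe3)2 with Me3SiCl should give the chloro enol silane F9, and NCS the 10,10-dichloro ketone F10. LiCl/Li2CO3 in DMF with gentle warming should eliminate HCl, and the route is rejoined at chloro enone 36.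

Further compounds
F1 | step 14 | methyl (5Z,7E,9S,11Z)-9-(3-hydroxypropyl)-9-[(triethylsilyl)oxy]heptadeca-5,7,11-trienoate | CCCCC/C=C\C[C@@](/C=C/C=C\CCCC(=O)OC)(O[Si](CC)(CC)CC)CCCO
F2 | step 14 | methyl (5Z,7E,9S,11Z)-9-(3-iodopropyl)-9-[(triethylsilyl)oxy]heptadeca-5,7,11-trienoate | CCCCC/C=C\C[C@@](/C=C/C=C\CCCC(=O)OC)(O[Si](CC)(CC)CC)CCCI
F3 | step 14 | methyl (5Z,7E,9S,11Z)-9-(3-nitropropyl)-9-[(triethylsilyl)oxy]heptadeca-5,7,11-trienoate | CCCCC/C=C\C[C@@](/C=C/C=C\CCCC(=O)OC)(O[Si](CC)(CC)CC)CCC[N+](=O)[O-]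
F4 | step 14 | trimethylsilyl nitronate of F3 | CCCCC/C=C\C[C@@](/C=C/C=C\CCCC(=O)OC)(O[Si](CC)(CC)CC)CCC=[N+]([O-])O[Si](C)(C)C
F5 | step 14 | N-(trimethylsilyloxy)isoxazolidine corresponding to 27 (C9 saturated, C7, C8, C12 as in 27) | CCCCC/C=C\C[C@@]1(O[Si](CC)(CC)CC)CCC2N(O[Si](C)(C)C)O[C@@H](/C=C\CCCC(=O)OC)[C@H]12
F6 | step 17 | 7-O-trimethylsilyl C9 trimethylsilyl enol ether of 29 | CCCCC/C=C\C[C@@]1(O[Si](CC)(CC)CC)CC=C(O[Si](C)(C)C)[C@@H]1[C@H](/C=C\CCCC(=O)OC)O[Si](C)(C)C
F7 | step 17 | 10-chloro 7-O-trimethylsilyl derivative of 29 | CCCCC/C=C\C[C@@]1(O[Si](CC)(CC)CC)CC(Cl)C(=O)[C@@H]1[C@H](/C=C\CCCC(=O)OC)O[Si](C)(C)C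
F8 | step 17 | 10-chloro derivative of 29 | CCCCC/C=C\C[C@@]1(O[Si](CC)(CC)CC)CC(Cl)C(=O)[C@@H]1[C@H](/C=C\CCCC(=O)OC)O
F9 | step 18 | C9 trimethylsilyl enol ether of 32 | CCCCC/C=C\C[C@@]1(O[Si](CC)(CC)CC)CC(Cl)=C(O[Si](C)(C)C)[C@@H]1[C@H](/C=C\CCCC(=O)OC)OC(C)=O
F10 | step 18 | 10,10-dichloro derivative of 30 | CCCCC/C=C\C[C@@]1(O[Si](CC)(CC)CC)CC(Cl)(Cl)C(=O)[C@@H]1[C@H](/C=C\CCCC(=O)OC)OC(C)=O
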